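The flavanonol is cut at O1–C8a and C4–C4a into a prenylated fluororesorcinol (ring A) and a D-erythronate-derived C2–C3–C4 unit that carries ring B. Ring B is a 2-alkylresorcinol: its geranyl-bearing C3' lies between the oxygens on C2' and C4', the signature of a vinylketene–ynol ether benzannulation, so the ring is made, not bought. In one operation a diazo enone and a geranyl siloxyalkyne form C1'–C2', C2'–C3', C4'–C5' and C5'–C6' and close ring B, while C2 and C3 pass through unchanged. The precursor is an E α'-diazo enone whose anti diad is held as a 3-O-MOM and a 2-O-TBS ether (flavonoid numbering) beside a Weinreb amide, the future C4.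

Key step: step 10

Assumption: ester 1 (the 3,4-acetonide of methyl D-erythronate) is bought as a chiral-pool reagent; it is otherwise two routine steps from D-isoascorbic acid.

Design remark: the two diad oxygens are differentiated from the start (acetal on the future O3, silyl on the future O1), because only one of them may act as nucleophile in the closure of ring C and the 3-O group must not migrate under base.

Step 1
Reactants: 1 methyl 3,4-O-isopropylidene-D-erythronate
Product: 2 methyl 3,4-O-isopropylidene-2-O-(methoxymethyl)-D-erythronate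
Conditions: MOMCl, i-Pr2NEt, Bu4NI (cat.), CH2Cl2, 0 → 40 °C
Reagents that add atoms: chloromethyl methyl ether, COCCl
Why: Williamson-type O-alkylation of the only free hydroxyl places, without any selectivity question, the acetal that will guard O3 of ring C to the end; no stereocentre is touched.

Step 2
Reactants: 2 MOM-protected acetonide ester
Product: 3 2-O-(methoxymethyl)-D-erythrono-1,4-lactone
Conditions: AcOH–H2O (4:1), 50 °C; then toluene azeotrope
Reagents that add atoms: none
Why: Acid-catalysed acetal hydrolysis frees O3 and O4 and the primary hydroxyl closes the γ-lactone (transesterification), so the secondary 3-OH is the single hydroxyl left; the α-acyl MOM ether should survive aqueous acetic acid.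

Step 3
Reactants: 3 hydroxy lactone
Product: 4 3-O-(tert-butyldimethylsilyl)-2-O-(methoxymethyl)-D-erythrono-1,4-lactone
Conditions: TBSCl, imidazole, DMF, rt
Reagents that add atoms: tert-butyldimethylsilyl chloride, CC(C)(C)[Si](C)(C)Cl
Why: Silylation of the one free secondary alcohol installs the group that will later be removed alone to release the ring-closing oxygen; no stereocentre is formed.

Step 4
Reactants: 4 bis-protected lactone
Product: 5 (2R,3R)-3-(tert-butyldimethylsilyloxy)-4-hydroxy-N-methoxy-2-(methoxymethoxy)-N-methylbutanamide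
Conditions: MeNHOMe·HCl, AlMe3, CH2Cl2, 0 °C → rt
Reagents that add atoms: N,O-dimethylhydroxylamine hydrochloride, CNOC.Cl
Why: Weinreb aminolysis of the lactone by the aluminium amide opens the ring to the N-methoxy-N-methylamide and the primary alcohol; the aluminium alkoxide is a poor silyl acceptor, so the TBS group should stay on O3, and the crude alcohol is oxidised at once to forestall relactonisation.

Step 5
Reactants: 5 hydroxy Weinreb amide
Product: 6 (2R,3S)-3-(tert-butyldimethylsilyloxy)-N-methoxy-2-(methoxymethoxy)-N-methyl-4-oxobutanamide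
Conditions: Dess–Martin periodinane, NaHCO3, CH2Cl2, 0 °C → rt
Reagents that add atoms: none
Why: Dess–Martin oxidation of the primary alcohol under buffered, non-basic conditions should give the α-silyloxy aldehyde without epimerisation (the descriptor changes only through priorities).

Step 6
Reactants: 6 aldehyde
Product: 7 (2R,3R,4E)-3-(tert-butyldimethylsilyloxy)-N-methoxy-2-(methoxymethoxy)-N-methyl-6-oxohept-4-enamide
Conditions: Ph3P=CHC(O)CH3, CH2Cl2, rt
Reagents that add atoms: 1-(triphenyl-λ5-phosphanylidene)propan-2-one, CC(=O)C=P(c1ccccc1)(c1ccccc1)c1ccccc1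
Why: Wittig olefination with a stabilised acylmethylene ylide gives the E enone under neutral conditions that leave the adjacent stereocentre alone.

Step 7
Reactants: 7 methyl enone
Product: 9 (2R,3R,4E)-7-diazo-3-(tert-butyldimethylsilyloxy)-N-methoxy-2-(methoxymethoxy)-N-methyl-6-oxohept-4-enamide, via trifluoroacetyl diketone 8 (not isolated)
Conditions: LiN(SiMe3)2, THF, −78 °C; CF3CO2CH2CF3; then MeSO2N3, Et3N, H2O, MeCN, rt
Reagents that add atoms: methanesulfonyl azide, CS(=O)(=O)N=[N+]=[N-]; 2,2,2-trifluoroethyl trifluoroacetate, FC(F)(F)COC(=O)C(F)(F)F (its acyl group is carried by intermediate 8 only)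
Why: Detrifluoroacetylative diazo transfer: the kinetic α'-enolate of the methyl ketone is acylated, and the activated 1,3-dicarbonyl compound undergoes Regitz-type diazo transfer with loss of the trifluoroacetyl group, which gives the α'-diazo enone without touching the enone, the amide or the stereocentres.

Step 8
Reactants: 10 geranyl bromide
Product: 11 (4E)-5,9-dimethyldeca-4,8-dien-1-yne
Conditions: HC≡CMgBr (excess), CuCl (cat.), THF, 0 → 50 °C
Reagents that add atoms: ethynylmagnesium bromide, C#C[Mg]Br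
Why: Copper-catalysed SN2 coupling of the allylic bromide with the alkynyl Grignard reagent should give the skipped enyne with the E alkene intact.

Step 9
Reactants: 11 geranyl acetylene
Product: 14 triisopropyl{[(4E)-5,9-dimethyldeca-4,8-dien-1-yn-1-yl]oxy}silane, via lithium acetylide 12 (not isolated), via lithium ynolate 13 (not isolated)
Conditions: n-BuLi, THF, −78 °C; LiOOt-Bu (from t-BuOOH and LiN(SiMe3)2), −78 → 0 °C; i-Pr3SiOSO2CF3, −78 → 0 °C
Reagents that add atoms: tert-butyl hydroperoxide, CC(C)(C)OO; triisopropylsilyl trifluoromethanesulfonate, CC(C)[Si](C(C)C)(C(C)C)OS(=O)(=O)C(F)(F)F; n-butyllithium, [Li]CCCC (lithium of 12 and 13 only)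
Why: Electrophilic oxygen transfer from the lithium peroxide to the acetylide carbon gives the ynolate, which the hard silyl triflate traps on oxygen (acetylide oxidation followed by O-silylation); the trisubstituted alkenes are inert to the anionic peroxide.

Step 10
Reactants: 9 diazo enone, 14 geranyl siloxyalkyne
Product: 18 (2R,3R)-3-(tert-butyldimethylsilyloxy)-3-{3-[(2E)-3,7-dimethylocta-2,6-dien-1-yl]-2-hydroxy-4-(triisopropylsilyloxy)phenyl}-N-methoxy-2-(methoxymethoxy)-N-methylpropanamide, via vinylketene 15 (not isolated), via 4-alkenylcyclobutenone 16 (not isolated), via dienylketene 17 (not isolated)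
Conditions: hν (254 nm), ClCH2CH2Cl, rt, 14 in excess; then 80 °C
Reagents that add atoms: none
Why: Irradiation expels N2 and the alkenyl group shifts to the carbene carbon (Wolff rearrangement, forming C5'–C6') to give vinylketene 15, whose carbonyl carbon is attacked by the nucleophilic, geranyl-bearing carbon of the oxygen-polarised alkyne 14, so that a formal [2+2] cycloaddition (C2'–C3' and C4'–C5') gives cyclobutenone 16. Heating opens 16 by four-electron conrotatory cleavage to dienylketene 17, and ring B is closed by a thermal six-electron disrotatory electrocyclisation that joins the ketene carbon to the terminal alkene carbon (C1'–C2'), after which the cyclohexadienone tautomerises to the phenol. The closest known reaction type is the Danheiser benzannulation in its photochemical diazo ketone form with siloxyalkynes, which gives 2-substituted resorcinol monosilyl ethers. No stereocentre is formed (the sp3 ring carbon of 16 is lost on aromatisation), and C2 and C3 are spectators held as ethers in a neutral medium. The selectivity needed is the orientation of the ketene–alkyne union; the siloxy group secures it by polarising the triple bond, which places geranyl at C3' between the C2' hydroxyl (ketene oxygen) and the C4' siloxy oxygen. Ring opening of 16 is reversible, so material should be funnelled through the dienylketene geometry that can cyclise.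

Step 11
Reactants: 18 ring B phenol
Product: 20 (2R,3R)-3-(tert-butyldimethylsilyloxy)-3-{3-[(2E)-3,7-dimethylocta-2,6-dien-1-yl]-2,4-bis(methoxymethoxy)phenyl}-N-methoxy-2-(methoxymethoxy)-N-methylpropanamide, via resorcinol 19 (not isolated)
Conditions: Bu4NF (1 equiv), THF, 0 °C; then i-Pr2NEt, MOMCl, Bu4NI (cat.), 0 → 40 °C
Reagents that add atoms: chloromethyl methyl ether, COCCl
Why: Fluoride cleaves the aryl silyl ether (phenoxide leaving group) much faster than the hindered secondary alkyl TBS ether, and O-alkylation of both phenols then leaves ring B with acetals only, which are stable to organolithium reagents and base and fall in the final acid step.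

Step 12
Reactants: 21 5-fluororesorcinol
Product: 22 1-fluoro-3,5-bis(methoxymethoxy)benzene
Conditions: MOMCl, i-Pr2NEt, CH2Cl2, 0 °C → rt
Reagents that add atoms: chloromethyl methyl ether, COCCl
Why: Double phenol O-alkylation installs the two acetal groups that protect ring A and direct both later metalations.

Step 13
Reactants: 22 fluororesorcinol bis-MOM ether, 23 prenyl bromide
Product: 25 5-fluoro-1,3-bis(methoxymethoxy)-2-(3-methylbut-2-en-1-yl)benzene, via aryllithium 24 (not isolated)
Conditions: n-BuLi, THF, −78 → −20 °C; CuBr·SMe2; 23, −78 °C → rt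
Reagents that add atoms: n-butyllithium, [Li]CCCC (lithium of 24 only)
Why: Directed ortho-metalation should occur at the C–H flanked by two coordinating MOM ethers, and copper-mediated SN2 allylation at the primary carbon of prenyl bromide then places the prenyl group at the future C6.

Step 14
Reactants: 25 prenylated fluoroarene, 20 ring B Weinreb amide
Product: 27 (2R,3R)-3-(tert-butyldimethylsilyloxy)-3-{3-[(2E)-3,7-dimethylocta-2,6-dien-1-yl]-2,4-bis(methoxymethoxy)phenyl}-1-[6-fluoro-2,4-bis(methoxymethoxy)-3-(3-methylbut-2-en-1-yl)phenyl]-2-(methoxymethoxy)propan-1-one, via aryllithium 26 (not isolated)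
Conditions: n-BuLi, THF, −78 °C; then 20, −78 °C
Reagents that add atoms: n-butyllithium, [Li]CCCC (lithium of 26 only)
Why: The two remaining ring hydrogens of 25 are equivalent and each is flanked by fluorine and a MOM ether, so directed ortho-lithiation is unambiguous; addition to the Weinreb amide gives a chelated tetrahedral adduct that releases the ketone only on work-up, which forms C4–C4a without over-addition, and −78 °C holds back loss of LiF.

Step 15
Reactants: 27 silyl-protected fluoro ketone
Product: 28 (2R,3R)-3-{3-[(2E)-3,7-dimethylocta-2,6-dien-1-yl]-2,4-bis(methoxymethoxy)phenyl}-1-[6-fluoro-2,4-bis(methoxymethoxy)-3-(3-methylbut-2-en-1-yl)phenyl]-3-hydroxy-2-(methoxymethoxy)propan-1-one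
Conditions: HF·pyridine, pyridine, THF, 0 °C → rt
Reagents that add atoms: none
Why: Buffered acidic fluoride cleaves the alkyl silyl ether (Si–F bond formation) and frees the single hydroxyl on C2 without base, so the β-hydroxy ketone is not exposed to retro-aldol conditions; acetals, alkenes and the aryl fluoride are inert.

Step 16
Reactants: 28 fluoro hydroxy ketone
Product: 29 (2R,3R)-2-{3-[(2E)-3,7-dimethylocta-2,6-dien-1-yl]-2,4-bis(methoxymethoxy)phenyl}-3,5,7-tris(methoxymethoxy)-6-(3-methylbut-2-en-1-yl)-2,3-dihydro-4H-chromen-4-one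
Conditions: KOt-Bu (1.0 equiv), THF, −40 → 0 °C
Reagents that add atoms: none
Why: Intramolecular SNAr: the C2 alkoxide adds to C8a, which the ortho carbonyl activates, and loss of fluoride from the Meisenheimer adduct forms O1–C8a and the six-membered ring C; no bond at C2 or C3 is broken, so the anti diad becomes the trans (2R,3R) arrangement, and the non-migrating 3-O-MOM ether keeps O3 out of a competing five-membered closure.

Step 17
Reactants: 29 penta-MOM flavanonol
Product: 30 (2R,3R)-2-{3-[(2E)-3,7-dimethylocta-2,6-dien-1-yl]-2,4-dihydroxyphenyl}-3,5,7-trihydroxy-6-(3-methylbut-2-en-1-yl)-2,3-dihydro-4H-chromen-4-one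
Conditions: HCl (2 M in MeOH), 40 °C
Reagents that add atoms: none
Why: Acid-catalysed acetal methanolysis should remove the four aryl MOM ethers and the one alkyl MOM ether as dimethoxymethane; the trans-2,3 arrangement is also the thermodynamically preferred one, so reversible ionisation at C2 should not erode it.

Compound list
1 | methyl 3,4-O-isopropylidene-D-erythronate, methyl (2R)-2-[(4R)-2,2-dimethyl-1,3-dioxolan-4-yl]-2-hydroxyacetate | COC(=O)[C@H](O)[C@H]1COC(C)(C)O1 | starting material
2 | methyl 3,4-O-isopropylidene-2-O-(methoxymethyl)-D-erythronate | COC(=O)[C@H](OCOC)[C@H]1COC(C)(C)O1 | intermediate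
3 | 2-O-(methoxymethyl)-D-erythrono-1,4-lactone, (3R,4R)-4-hydroxy-3-(methoxymethoxy)oxolan-2-one | O=C1[C@H](OCOC)[C@H](O)CO1 | intermediate
4 | 3-O-(tert-butyldimethylsilyl)-2-O-(methoxymethyl)-D-erythrono-1,4-lactone | O=C1[C@H](OCOC)[C@H](O[Si](C)(C)C(C)(C)C)CO1 | intermediate
5 | (2R,3R)-3-(tert-butyldimethylsilyloxy)-4-hydroxy-N-methoxy-2-(methoxymethoxy)-N-methylbutanamide | CON(C)C(=O)[C@H](OCOC)[C@H](O[Si](C)(C)C(C)(C)C)CO | intermediate
6 | (2R,3S)-3-(tert-butyldimethylsilyloxy)-N-methoxy-2-(methoxymethoxy)-N-methyl-4-oxobutanamide | CON(C)C(=O)[C@H](OCOC)[C@H](O[Si](C)(C)C(C)(C)C)C=O | intermediate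
7 | (2R,3R,4E)-3-(tert-butyldimethylsilyloxy)-N-methoxy-2-(methoxymethoxy)-N-methyl-6-oxohept-4-enamide | CON(C)C(=O)[C@H](OCOC)[C@H](O[Si](C)(C)C(C)(C)C)/C=C/C(C)=O | intermediate
8 | (2R,3R,4E)-3-(tert-butyldimethylsilyloxy)-9,9,9-trifluoro-N-methoxy-2-(methoxymethoxy)-N-methyl-6,8-dioxonon-4-enamide (as its enolate) | CON(C)C(=O)[C@H](OCOC)[C@H](O[Si](C)(C)C(C)(C)C)/C=C/C(=O)CC(=O)C(F)(F)F | intermediate
9 | (2R,3R,4E)-7-diazo-3-(tert-butyldimethylsilyloxy)-N-methoxy-2-(methoxymethoxy)-N-methyl-6-oxohept-4-enamide | CON(C)C(=O)[C@H](OCOC)[C@H](O[Si](C)(C)C(C)(C)C)/C=C/C(=O)C=[N+]=[N-] | intermediate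
10 | geranyl bromide, (2E)-1-bromo-3,7-dimethylocta-2,6-diene | CC(C)=CCC/C(C)=C/CBr | starting material
11 | (4E)-5,9-dimethyldeca-4,8-dien-1-yne | CC(C)=CCC/C(C)=C/CC#C | intermediate
12 | lithium acetylide of 11 | CC(C)=CCC/C(C)=C/CC#C[Li] | intermediate
13 | lithium (4E)-5,9-dimethyldeca-4,8-dien-1-yn-1-olate | CC(C)=CCC/C(C)=C/CC#CO[Li] | intermediate
14 | triisopropyl{[(4E)-5,9-dimethyldeca-4,8-dien-1-yn-1-yl]oxy}silane | CC(C)=CCC/C(C)=C/CC#CO[Si](C(C)C)(C(C)C)C(C)C | intermediate
15 | vinylketene, (2R,3R,4E)-3-(tert-butyldimethylsilyloxy)-N-methoxy-2-(methoxymethoxy)-N-methyl-7-oxohepta-4,6-dienamide | CON(C)C(=O)[C@H](OCOC)[C@H](O[Si](C)(C)C(C)(C)C)/C=C/C=C=O | intermediate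
16 | 2-geranyl-3-(triisopropylsilyloxy)cyclobut-2-en-1-one carrying the E-alkenyl diad chain at C4 (both C4 epimers) | CON(C)C(=O)[C@H](OCOC)[C@H](O[Si](C)(C)C(C)(C)C)/C=C/C1C(=O)C(C/C=C(\C)CCC=C(C)C)=C1O[Si](C(C)C)(C(C)C)C(C)C | intermediate
17 | dienylketene from ring opening of 16 (2-geranyl-3-siloxy-hexa-1,3,5-trien-1-one with the diad chain at C6) | CON(C)C(=O)[C@H](OCOC)[C@H](O[Si](C)(C)C(C)(C)C)/C=C/C=C(O[Si](C(C)C)(C(C)C)C(C)C)\C(C/C=C(\C)CCC=C(C)C)=C=O | intermediate
18 | (2R,3R)-3-(tert-butyldimethylsilyloxy)-3-{3-[(2E)-3,7-dimethylocta-2,6-dien-1-yl]-2-hydroxy-4-(triisopropylsilyloxy)phenyl}-N-methoxy-2-(methoxymethoxy)-N-methylpropanamide | CON(C)C(=O)[C@H](OCOC)[C@H](O[Si](C)(C)C(C)(C)C)c1ccc(O[Si](C(C)C)(C(C)C)C(C)C)c(C/C=C(\C)CCC=C(C)C)c1O | intermediate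
19 | (2R,3R)-3-(tert-butyldimethylsilyloxy)-3-{3-[(2E)-3,7-dimethylocta-2,6-dien-1-yl]-2,4-dihydroxyphenyl}-N-methoxy-2-(methoxymethoxy)-N-methylpropanamide (formed as its ammonium phenoxide) | CON(C)C(=O)[C@H](OCOC)[C@H](O[Si](C)(C)C(C)(C)C)c1ccc(O)c(C/C=C(\C)CCC=C(C)C)c1O | intermediate
20 | (2R,3R)-3-(tert-butyldimethylsilyloxy)-3-{3-[(2E)-3,7-dimethylocta-2,6-dien-1-yl]-2,4-bis(methoxymethoxy)phenyl}-N-methoxy-2-(methoxymethoxy)-N-methylpropanamide | CON(C)C(=O)[C@H](OCOC)[C@H](O[Si](C)(C)C(C)(C)C)c1ccc(OCOC)c(C/C=C(\C)CCC=C(C)C)c1OCOC | intermediate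
21 | 5-fluororesorcinol | Oc1cc(F)cc(O)c1 | starting material
22 | 1-fluoro-3,5-bis(methoxymethoxy)benzene | COCOc1cc(F)cc(OCOC)c1 | intermediate
23 | prenyl bromide, 1-bromo-3-methylbut-2-ene | CC(C)=CCBr | starting material
24 | 4-fluoro-2,6-bis(methoxymethoxy)phenyllithium | [Li]c1c(OCOC)cc(F)cc1OCOC | intermediate
25 | 5-fluoro-1,3-bis(methoxymethoxy)-2-(3-methylbut-2-en-1-yl)benzene | COCOc1cc(F)cc(OCOC)c1CC=C(C)C | intermediate
26 | 6-fluoro-2,4-bis(methoxymethoxy)-3-(3-methylbut-2-en-1-yl)phenyllithium | [Li]c1c(F)cc(OCOC)c(CC=C(C)C)c1OCOC | intermediate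
27 | (2R,3R)-3-(tert-butyldimethylsilyloxy)-3-{3-[(2E)-3,7-dimethylocta-2,6-dien-1-yl]-2,4-bis(methoxymethoxy)phenyl}-1-[6-fluoro-2,4-bis(methoxymethoxy)-3-(3-methylbut-2-en-1-yl)phenyl]-2-(methoxymethoxy)propan-1-one | COCOc1cc(F)c(C(=O)[C@H](OCOC)[C@H](O[Si](C)(C)C(C)(C)C)c2ccc(OCOC)c(C/C=C(\C)CCC=C(C)C)c2OCOC)c(OCOC)c1CC=C(C)C | intermediate
28 | (2R,3R)-3-{3-[(2E)-3,7-dimethylocta-2,6-dien-1-yl]-2,4-bis(methoxymethoxy)phenyl}-1-[6-fluoro-2,4-bis(methoxymethoxy)-3-(3-methylbut-2-en-1-yl)phenyl]-3-hydroxy-2-(methoxymethoxy)propan-1-one | COCOc1cc(F)c(C(=O)[C@H](OCOC)[C@H](O)c2ccc(OCOC)c(C/C=C(\C)CCC=C(C)C)c2OCOC)c(OCOC)c1CC=C(C)C | intermediate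
29 | (2R,3R)-2-{3-[(2E)-3,7-dimethylocta-2,6-dien-1-yl]-2,4-bis(methoxymethoxy)phenyl}-3,5,7-tris(methoxymethoxy)-6-(3-methylbut-2-en-1-yl)-2,3-dihydro-4H-chromen-4-one | CC(C)=CCC/C(C)=C/Cc1c(OCOC)ccc([C@H]2Oc3cc(OCOC)c(CC=C(C)C)c(OCOC)c3C(=O)[C@@H]2OCOC)c1OCOC | intermediate
30 | (2R,3R)-2-{3-[(2E)-3,7-dimethylocta-2,6-dien-1-yl]-2,4-dihydroxyphenyl}-3,5,7-trihydroxy-6-(3-methylbut-2-en-1-yl)-2,3-dihydro-4H-chromen-4-one (CNP0166115.1) | CC(C)=CCC/C(C)=C/Cc1c(O)ccc([C@H]2Oc3cc(O)c(CC=C(C)C)c(O)c3C(=O)[C@@H]2O)c1O | target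

Total step count: 17.
Longest linear sequence: 13 steps (steps 1–7, 10, 11, 14, 15, 16, 17).

Steps most likely to fail

Step 10 (benzannulation). The photogenerated vinylketene may dimerise or acylate the phenol product faster than the siloxyalkyne captures it, or the diazo enone may degrade under the lamp. Fallback: setting out from diazo enone 9, a silver-catalysed Wolff rearrangement in the dark (AgO2CPh, Et3N, THF–H2O) would trap ketene 15 with water as the E β,γ-unsaturated acid F1 (Arndt–Eistert-type homologation). 1-Chloro-N,N,2-trimethylprop-1-en-1-amine would convert it under neutral conditions into the acid chloride F2. Slow addition of Et3N to F2 and an excess of alkyne 14 in toluene at 80 °C would then regenerate 15 by dehydrochlorination at a low stationary concentration, without light. Ketene–siloxyalkyne cycloaddition and the thermal cascade through 16 and 17 follow as before, and the route is rejoined at phenol 18.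

Step 16 (closure of ring C). Retro-aldol cleavage of the β-alkoxide, or base-induced β-elimination that reopens the new ring, may outrun fluoride displacement. Fallback: a chlorine analogue closed by metal catalysis instead of by a free alkoxide, setting out from prenyl bromide 23 and amide 20 with commercial 5-chlororesorcinol in place of 21. MOMCl and i-Pr2NEt would give the bis-MOM ether F3. Lithiation between the acetal oxygens (n-BuLi, −78 °C) would give the aryllithium F4, and copper-mediated allylation with 23 the prenyl arene F5. A second lithiation next to chlorine would give the aryllithium F6, which adds to 20 to give the chloro ketone F7, and HF·pyridine would give the chloro alcohol F8. Intramolecular C–O coupling of the Buchwald–Hartwig type (Pd(OAc)2, di-tert-butyl(2',4',6'-triisopropylbiphenyl-2-yl)phosphine, Cs2CO3, toluene, 80 °C) would then form O1–C8a with the alcohol bound to palladium in a weakly basic, non-polar medium, and the route is rejoined at 29.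

Step 14 (fragment union). The di-ortho-substituted aryllithium may lose LiF (aryne formation) or deprotonate the amide before it adds to the hindered, α-branched Weinreb amide. Fallback: setting out from amide 20, reduction with i-Bu2AlH (THF, −78 °C) would give the aldehyde F9, a far better electrophile. Aryllithium 26 should add to it rapidly at −78 °C to give the carbinol F10 as a mixture of epimers at the new centre. Dess–Martin oxidation would remove that centre and rejoin the route at ketone 27.

Further compounds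
F1 | step 10 | (3E,5R,6R)-5-(tert-butyldimethylsilyloxy)-7-[methoxy(methyl)amino]-6-(methoxymethoxy)-7-oxohept-3-enoic acid | CON(C)C(=O)[C@H](OCOC)[C@H](O[Si](C)(C)C(C)(C)C)/C=C/CC(=O)O
F2 | step 10 | (3E,5R,6R)-5-(tert-butyldimethylsilyloxy)-7-[methoxy(methyl)amino]-6-(methoxymethoxy)-7-oxohept-3-enoyl chloride | CON(C)C(=O)[C@H](OCOC)[C@H](O[Si](C)(C)C(C)(C)C)/C=C/CC(=O)Cl
F3 | step 16 | 1-chloro-3,5-bis(methoxymethoxy)benzene | COCOc1cc(Cl)cc(OCOC)c1
F4 | step 16 | 4-chloro-2,6-bis(methoxymethoxy)phenyllithium | [Li]c1c(OCOC)cc(Cl)cc1OCOC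
F5 | step 16 | 5-chloro-1,3-bis(methoxymethoxy)-2-(3-methylbut-2-en-1-yl)benzene | COCOc1cc(Cl)cc(OCOC)c1CC=C(C)C
F6 | step 16 | 6-chloro-2,4-bis(methoxymethoxy)-3-(3-methylbut-2-en-1-yl)phenyllithium | [Li]c1c(Cl)cc(OCOC)c(CC=C(C)C)c1OCOC
F7 | step 16 | (2R,3R)-3-(tert-butyldimethylsilyloxy)-1-[6-chloro-2,4-bis(methoxymethoxy)-3-(3-methylbut-2-en-1-yl)phenyl]-3-{3-[(2E)-3,7-dimethylocta-2,6-dien-1-yl]-2,4-bis(methoxymethoxy)phenyl}-2-(methoxymethoxy)propan-1-one | COCOc1cc(Cl)c(C(=O)[C@H](OCOC)[C@H](O[Si](C)(C)C(C)(C)C)c2ccc(OCOC)c(C/C=C(\C)CCC=C(C)C)c2OCOC)c(OCOC)c1CC=C(C)C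
F8 | step 16 | (2R,3R)-1-[6-chloro-2,4-bis(methoxymethoxy)-3-(3-methylbut-2-en-1-yl)phenyl]-3-{3-[(2E)-3,7-dimethylocta-2,6-dien-1-yl]-2,4-bis(methoxymethoxy)phenyl}-3-hydroxy-2-(methoxymethoxy)propan-1-one | COCOc1cc(Cl)c(C(=O)[C@H](OCOC)[C@H](O)c2ccc(OCOC)c(C/C=C(\C)CCC=C(C)C)c2OCOC)c(OCOC)c1CC=C(C)C
F9 | step 14 | (2R,3R)-3-(tert-butyldimethylsilyloxy)-3-{3-[(2E)-3,7-dimethylocta-2,6-dien-1-yl]-2,4-bis(methoxymethoxy)phenyl}-2-(methoxymethoxy)propanal | O=C[C@H](OCOC)[C@H](O[Si](C)(C)C(C)(C)C)c1ccc(OCOC)c(C/C=C(\C)CCC=C(C)C)c1OCOC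
F10 | step 14 | (2S,3R)-3-(tert-butyldimethylsilyloxy)-3-{3-[(2E)-3,7-dimethylocta-2,6-dien-1-yl]-2,4-bis(methoxymethoxy)phenyl}-1-[6-fluoro-2,4-bis(methoxymethoxy)-3-(3-methylbut-2-en-1-yl)phenyl]-2-(methoxymethoxy)propan-1-ol (both C1 epimers) | COCOc1cc(F)c(C(O)[C@H](OCOC)[C@H](O[Si](C)(C)C(C)(C)C)c2ccc(OCOC)c(C/C=C(\C)CCC=C(C)C)c2OCOC)c(OCOC)c1CC=C(C)C
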